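**Retrosynthetic overview**
- Ring C is opened at O1–C2 and C3–C4: target 16 comes from the o-hydroxyaryl ynone 14 by amine-mediated 6-endo closure, and 14 from salicylaldehyde 10 plus the purchased ring B alkyne 11.
- Ring A (C4a, C5, C6, C7, C8, C8a) is disconnected at C8a–C4a: phenol 9 comes from the 4-alkenyl-4-methoxycyclobutenone 6 by thermal 4-pi ring opening and 6-pi ring closure.
- The strategy rests on this feature: the four adjacent oxygen-bearing carbons C8a, C8, C7 and C6 are the four ring carbons of dimethyl squarate 3. C5–H and C4a are the two alkene carbons of an (E)-3,3-diethoxypropenyl unit, whose acetal carbon becomes C4.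
- Cyclobutenone 6 comes from 3 and vinylstannane 2 (made from alkyne 1). Ring order: ring B bought, ring A in step 3, ring C in step 7.

Key step: step 3

Remark on the chemistry: the target has no stereocentre. Compounds 5, 6, 8 and 13 are racemates (one enantiomer drawn) whose stereocentres are erased in steps 3 and 6. Flavone numbering is used for the target.

**Route**

Step 1
Reactants: 1 3,3-diethoxyprop-1-yne
Product: 2 (E)-tributyl(3,3-diethoxyprop-1-enyl)stannane
Conditions: Bu3SnH (1.1 equiv), AIBN (cat.), neat, 85 °C
Reagents that add atoms: tributyltin hydride, CCCC[SnH](CCCC)CCCC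
Why: Radical-chain hydrostannylation of a terminal alkyne places tin on the terminal carbon, and reversible stannyl-radical addition at this temperature should equilibrate the alkene towards the E isomer; residual Z isomer would lead to the same arene in step 3 because the alkene geometry is lost on aromatization.

Step 2
Reactants: 2 (E)-tributyl(3,3-diethoxyprop-1-enyl)stannane (1.1 equiv), 3 dimethyl squarate (3,4-dimethoxycyclobut-3-ene-1,2-dione)
Product: 6 rac-4-[(E)-3,3-diethoxyprop-1-enyl]-2,3,4-trimethoxycyclobut-2-en-1-one, via vinyllithium 4 (not isolated), via lithium alkoxide 5 (not isolated)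
Conditions: n-BuLi (1.05 equiv), THF, −78 °C; then 3, THF, −78 °C; then MeOTf (1.5 equiv), −78 to 0 °C; aq NaHCO3
Reagents that add atoms: methyl trifluoromethanesulfonate, COS(=O)(=O)C(F)(F)F
Why: Tin–lithium exchange proceeds with retention of alkene geometry, the vinyllithium adds 1,2 to one of the two equivalent carbonyl groups of the squarate, and the lithium alkoxide is O-methylated by the hard electrophile MeOTf; the quaternary carbon forms racemic and is destroyed in step 3.

Step 3
Reactants: 6 rac-4-[(E)-3,3-diethoxyprop-1-enyl]-2,3,4-trimethoxycyclobut-2-en-1-one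
Product: 9 6-(diethoxymethyl)-2,3,4-trimethoxyphenol, via dienylketene 7 (not isolated), via cyclohexadienone 8 (not isolated)
Conditions: toluene (0.02 M, degassed, base-washed glassware), 110 °C; evaporate, use crude
Reagents that add atoms: none
Why: Heating opens the cyclobutenone by a conrotatory 4-pi electrocyclic reaction across the C1–C4 bond to give dienylketene 7, in which the former carbonyl carbon is the ketene carbon (future C8a) and the former quaternary carbon carries OMe (future C6). A disrotatory 6-pi electrocyclization then joins the ketene carbon to the distal alkene carbon (future C4a), closing ring A as a six-membered carbocycle in the form of cyclohexa-2,4-dienone 8, and enolization of 8 gives phenol 9. The closest known reaction type is the thermal ring expansion of squarate-derived 4-alkenyl-4-alkoxycyclobutenones to mono-protected hydroquinones. No stereocentre remains, because the sp3 carbon of 8 forms racemic and is flattened by the tautomerization. The step needs torquoselective opening with the alkenyl group turned inward, which the strong outward preference of the C4 methoxy donor should provide, and because ring opening is reversible a ketene of the wrong geometry can return to 6. The order OH, OMe, OMe, OMe, H, C-substituent around the ring follows from the connectivity of 6 alone, so the step makes no regiochemical choice.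

Step 4
Reactants: 9 6-(diethoxymethyl)-2,3,4-trimethoxyphenol
Product: 10 2-hydroxy-3,4,5-trimethoxybenzaldehyde
Conditions: 1 M HCl, THF, 0 °C to rt
Reagents that add atoms: water, O
Why: Acid-catalysed hydrolysis of a benzylic acetal is fast on this electron-rich ring and gives the hydrogen-bonded salicylaldehyde; any acetal-exchanged or oligomeric acetal material from step 3 should converge on the same aldehyde.

Step 5
Reactants: 10 2-hydroxy-3,4,5-trimethoxybenzaldehyde, 11 4-ethynyl-1,2-dimethoxybenzene (2.4 equiv)
Product: 13 rac-6-[3-(3,4-dimethoxyphenyl)-1-hydroxyprop-2-yn-1-yl]-2,3,4-trimethoxyphenol, via lithium acetylide 12 (not isolated)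
Conditions: 11, n-BuLi (2.3 equiv), THF, −78 °C; then 10, −78 to 0 °C; sat. aq NH4Cl; use crude
Reagents that add atoms: none
Why: Nucleophilic 1,2-addition of a lithium acetylide to an aldehyde, in which one equivalent of acetylide deprotonates the phenol and a second adds to the carbonyl of the lithium phenoxide; the carbinol stereocentre forms racemic and is removed in step 6.

Step 6
Reactants: 13 rac-6-[3-(3,4-dimethoxyphenyl)-1-hydroxyprop-2-yn-1-yl]-2,3,4-trimethoxyphenol
Product: 14 3-(3,4-dimethoxyphenyl)-1-(2-hydroxy-3,4,5-trimethoxyphenyl)prop-2-yn-1-one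
Conditions: activated MnO2 (excess), CH2Cl2, rt
Reagents that add atoms: none
Why: MnO2 oxidation is selective for the doubly activated (benzylic and propargylic) secondary alcohol and is a standard entry to o-hydroxyaryl ynones from such diols, the phenol being expected to survive these neutral heterogeneous conditions.

Step 7
Reactants: 14 3-(3,4-dimethoxyphenyl)-1-(2-hydroxy-3,4,5-trimethoxyphenyl)prop-2-yn-1-one
Product: 16 2-(3,4-dimethoxyphenyl)-6,7,8-trimethoxy-4H-chromen-4-one (target), via enaminone 15 (not isolated)
Conditions: Et2NH, EtOH, rt then 60 °C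
Reagents that add atoms: none
Why: Conjugate (aza-Michael) addition of Et2NH to the ynone gives enaminone 15, and the phenol oxygen then attacks the amine-bearing carbon in an addition–elimination that expels Et2NH and closes ring C in the 6-endo sense, avoiding the 5-exo closure to an aurone that simple bases favour.

**Compound list**
1 | 3,3-diethoxyprop-1-yne | C#CC(OCC)OCC | starting material
2 | (E)-tributyl(3,3-diethoxyprop-1-enyl)stannane | CCCC[Sn](CCCC)(CCCC)/C=C/C(OCC)OCC | intermediate
3 | dimethyl squarate (3,4-dimethoxycyclobut-3-ene-1,2-dione) | COC1=C(OC)C(=O)C1=O | starting material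
4 | (E)-(3,3-diethoxyprop-1-enyl)lithium, not isolated | [Li]/C=C/C(OCC)OCC | intermediate
5 | lithium rac-1-[(E)-3,3-diethoxyprop-1-enyl]-2,3-dimethoxy-4-oxocyclobut-2-en-1-olate, not isolated | CCOC(OCC)/C=C/[C@]1([O-])C(OC)=C(OC)C1=O.[Li+] | intermediate
6 | rac-4-[(E)-3,3-diethoxyprop-1-enyl]-2,3,4-trimethoxycyclobut-2-en-1-one | CCOC(OCC)/C=C/[C@]1(OC)C(OC)=C(OC)C1=O | intermediate
7 | (3Z,5E)-7,7-diethoxy-2,3,4-trimethoxyhepta-1,3,5-trien-1-one (dienylketene), not isolated | O=C=C(OC)/C(OC)=C(OC)\C=C\C(OCC)OCC | intermediate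
8 | rac-6-(diethoxymethyl)-2,3,4-trimethoxycyclohexa-2,4-dien-1-one, not isolated | CCOC(OCC)[C@H]1C=C(OC)C(OC)=C(OC)C1=O | intermediate
9 | 6-(diethoxymethyl)-2,3,4-trimethoxyphenol | CCOC(OCC)c1cc(OC)c(OC)c(OC)c1O | intermediate
10 | 2-hydroxy-3,4,5-trimethoxybenzaldehyde | O=Cc1cc(OC)c(OC)c(OC)c1O | intermediate
11 | 4-ethynyl-1,2-dimethoxybenzene | C#Cc1ccc(OC)c(OC)c1 | starting material
12 | lithium (3,4-dimethoxyphenyl)acetylide, not isolated | [Li]C#Cc1ccc(OC)c(OC)c1 | intermediate
13 | rac-6-[3-(3,4-dimethoxyphenyl)-1-hydroxyprop-2-yn-1-yl]-2,3,4-trimethoxyphenol | COc1ccc(C#C[C@H](O)c2cc(OC)c(OC)c(OC)c2O)cc1OC | intermediate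
14 | 3-(3,4-dimethoxyphenyl)-1-(2-hydroxy-3,4,5-trimethoxyphenyl)prop-2-yn-1-one | COc1ccc(C#CC(=O)c2cc(OC)c(OC)c(OC)c2O)cc1OC | intermediate
15 | (2E)-3-(diethylamino)-3-(3,4-dimethoxyphenyl)-1-(2-hydroxy-3,4,5-trimethoxyphenyl)prop-2-en-1-one, not isolated | CCN(CC)/C(=C/C(=O)c1cc(OC)c(OC)c(OC)c1O)c1ccc(OC)c(OC)c1 | intermediate
16 | 2-(3,4-dimethoxyphenyl)-6,7,8-trimethoxy-4H-chromen-4-one | COc1ccc(-c2cc(=O)c3cc(OC)c(OC)c(OC)c3o2)cc1OC | target

**Step count and risk**

Total step count: 7. Longest linear sequence: 7 steps (1 → 2 → 6 → 9 → 10 → 13 → 14 → 16); alkyne 11 is used as purchased.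

Steps most likely to fail:

Step 3. The ortho-hydroxybenzylic acetal may lose ethanol at 110 °C and oligomerize through a quinone methide, and any Z-alkenyl material may close slowly enough for the ketene to dimerize. The fallback installs C4 after ring A is made, so that no carrier group passes through the thermolysis. It sets out from 3. Tributyl(vinyl)stannane and n-BuLi (THF, −78 °C) give vinyllithium F1, which adds to 3 to give lithium 1-ethenyl-2,3-dimethoxy-4-oxocyclobut-2-en-1-olate F2. MeOTf converts this to rac-4-ethenyl-2,3,4-trimethoxycyclobut-2-en-1-one F3. Heating in toluene opens F3 to (3Z)-2,3,4-trimethoxyhexa-1,3,5-trien-1-one F4, which closes to 2,3,4-trimethoxycyclohexa-2,4-dien-1-one F5 and tautomerizes to 2,3,4-trimethoxyphenol F6. Magnesium-mediated ortho-formylation (MgCl2, Et3N, paraformaldehyde, MeCN, reflux; Casnati–Skattebøl conditions) at the only free ortho position then gives 10, where the route is rejoined.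

Step 2. The hindered tertiary lithium alkoxide may be captured incompletely by MeOTf, with retro-addition or MeOTf-initiated polymerization of THF on warming. The fallback separates carbon–carbon bond formation from etherification. It sets out from 3 and 4: quenching the adduct at −78 °C with aqueous NH4Cl gives rac-4-[(E)-3,3-diethoxyprop-1-enyl]-4-hydroxy-2,3-dimethoxycyclobut-2-en-1-one F7. This carbinol is methylated under silver-assisted conditions (MeI, Ag2O, K2CO3, MeCN, rt, dark; Purdie methylation) to return to 6.

Step 6. MnO2 may oxidize the electron-rich free phenol ring to a quinone, or the ortho-hydroxybenzylic alcohol 13 may ionize to a quinone methide before it is oxidized. The fallback masks the phenol across the addition and oxidation. It sets out from 10: TBSCl, imidazole and DMF give 2-[(tert-butyldimethylsilyl)oxy]-3,4,5-trimethoxybenzaldehyde F8. Addition of 12 (1.1 equiv, THF, −78 °C, cold AcOH quench to suppress silyl migration) gives rac-1-{2-[(tert-butyldimethylsilyl)oxy]-3,4,5-trimethoxyphenyl}-3-(3,4-dimethoxyphenyl)prop-2-yn-1-ol F9. MnO2 in CH2Cl2 gives 1-{2-[(tert-butyldimethylsilyl)oxy]-3,4,5-trimethoxyphenyl}-3-(3,4-dimethoxyphenyl)prop-2-yn-1-one F10. TBAF buffered with AcOH (THF, 0 °C) removes the silyl group and returns to 14.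

Further compounds
F1 | step 3 | vinyllithium | [Li]C=C
F2 | step 3 | lithium rac-1-ethenyl-2,3-dimethoxy-4-oxocyclobut-2-en-1-olate | C=C[C@]1([O-])C(OC)=C(OC)C1=O.[Li+]
F3 | step 3 | rac-4-ethenyl-2,3,4-trimethoxycyclobut-2-en-1-one | C=C[C@]1(OC)C(OC)=C(OC)C1=O
F4 | step 3 | (3Z)-2,3,4-trimethoxyhexa-1,3,5-trien-1-one | O=C=C(OC)/C(OC)=C(OC)\C=C
F5 | step 3 | 2,3,4-trimethoxycyclohexa-2,4-dien-1-one | O=C1CC=C(OC)C(OC)=C1OC
F6 | step 3 | 2,3,4-trimethoxyphenol | COc1ccc(O)c(OC)c1OC
F7 | step 2 | rac-4-[(E)-3,3-diethoxyprop-1-enyl]-4-hydroxy-2,3-dimethoxycyclobut-2-en-1-one | CCOC(OCC)/C=C/[C@]1(O)C(OC)=C(OC)C1=O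
F8 | step 6 | 2-[(tert-butyldimethylsilyl)oxy]-3,4,5-trimethoxybenzaldehyde | CC(C)(C)[Si](C)(C)Oc1c(C=O)cc(OC)c(OC)c1OC
F9 | step 6 | rac-1-{2-[(tert-butyldimethylsilyl)oxy]-3,4,5-trimethoxyphenyl}-3-(3,4-dimethoxyphenyl)prop-2-yn-1-ol | COc1ccc(C#C[C@H](O)c2cc(OC)c(OC)c(OC)c2O[Si](C)(C)C(C)(C)C)cc1OC
F10 | step 6 | 1-{2-[(tert-butyldimethylsilyl)oxy]-3,4,5-trimethoxyphenyl}-3-(3,4-dimethoxyphenyl)prop-2-yn-1-one | COc1ccc(C#CC(=O)c2cc(OC)c(OC)c(OC)c2O[Si](C)(C)C(C)(C)C)cc1OC
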